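In a one-step world you read one time constant and are done. Here a dissolving gas feeds a catalytic loop, so you want one time that joins them.

substrate 0.10 M; gas 34 mM (held); free catalyst 0.081 mol%; time 8.0 min

    substrate + free catalyst → catalyst intermediate A (k1 = 150 /M/s)
    reagent + catalyst intermediate A → catalyst intermediate B (k2 = 180 /M/s)
    catalyst intermediate B ⇌ free catalyst + target (K3 = 5.2 M, k3 = 1200 /s)
    gas ⇌ reagent, rate k4*(csat - [reagent]) (k4 = 0.0078 /s, csat = 34 mM)

- autumn: doubling the amount of free catalyst, all else as stated
- midnight: doubling the saturation concentration of gas, all else as stated
- dusk: doubling the transfer coefficient of step 4, all else as stated

- at the start none of reagent is dissolved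
- run time (flask): 8.0 min

- how much target there is at 8.0 min, in percent of the substrate charged
- the change that raises the amount of target at 8.0 min, in percent of the substrate charged most ("none" if none brings more than 2 percentage points) (autumn / midnight / dusk / none)
- amount of target at 8.0 min, in percent of the substrate charged, after midnight

Here is my reckoning. Let catalyst intermediate A be the resting state. Dissolved reagent is then a tank filled by the gas crossing, with a time of 128 s, and drained by the second step, with a time of 68.6 s. It levels off with a lag of 44.7 s. Add the two times and multiply by the charge over the saturation, 2.94, and you get the clearing time 9.65 min, the time the whole charge needs at that steady delivery.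

The correction is free catalyst, a share of 14.2% at full substrate. Reagent rises to recover part of that loss, so 34.9% of the share counts, and the time stretches to 10.1 min. By this reckoning, this flask holds 71.5% of the charge as target at the asked time.

Now turn the settings. Autumn halves the draining time, which gives a clearing time of 7.97 min. Dusk halves the filling time, which gives 6.50 min. Midnight halves the whole, so I pick midnight. Corrected, my clearing time for midnight is 5.35 min, which is shorter than the run. So I let delivery hold until substrate falls to 25.6%, and after that I let substrate decay with a time of 82.3 s. That estimate gives 97.6%.

The forecast says 66.5%, midnight and 93%, on the ground that “Reagent sits at quasi-steady state”. Both its yields lie below mine.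

The simulation gives 67.1%, midnight and 93.6%, with gains of 20 percentage points for autumn, 27 points for midnight and 18 points for dusk, so autumn passes dusk, against my clearing times. In this flask the run less its lag is 75.2% of the clearing time, and net turnover of the substrate's capture reaches 67.1%. In this flask, with all else held, the yield has moved by 5 points at loadings of 0.069 mol% and 0.095 mol%. For the neighbour at 0.25 M of substrate, with the loading and the time held, the clearing time is 19.1 min, which predicts 40.0%, and that flask stands at 39.6%.

Its constants were chosen freely; the flask was simulated.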